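## Retrosynthetic overview

1. The C8–O ester is made last-but-one from macrocyclic alcohol 27 and silyl-protected (R)-3-hydroxyisobutyric acid 34, whose stereocentre comes from an ene-reductase reduction; global desilylation ends the route.
2. The ten-membered carbocycle is formed last, by ring-closing metathesis at C1=C10 of seco-diene 26 (ring-cis trisubstituted olefin).
3. The C7–C8 bond and both of its stereocentres come from a zinc Barbier allylation of 3-methylbut-3-enal with (6R)-bromomethyl butenolide 22; this turns the butenolide into the trans α-methylene-γ-lactone.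
4. The butenolide ring is formed first, by Pd carbonylative lactonisation of Z-iodo allylic alcohol 17 (Red-Al/I2 on propargylic alcohol 14); C6 is set by Me2Zn/ProPhenol-catalysed alkynylation of enal 11.
5. Enal 11 (C4=C5 geometry, C15 oxygen) comes from syn-carbocupration of ynoate 6, made from propargyl alcohol.

Assumption: the SMILES is read literally, so the methyl-bearing C1=C10 olefin is ring-cis (CIP Z) and C4=C5 is ring-trans (CIP Z because of CH2OH); atom labels follow germacrane numbering (lactone O on C6, ring fusion C6/C7, ester on C8, CH2OH = C15 on C4, methyl = C14 on C10).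

## Route

Step 1
Reactants: 1 prop-2-yn-1-ol; 2 tert-butyl(chloro)diphenylsilane (TBDPSCl)
Product: 3 tert-butyl(diphenyl)(prop-2-yn-1-yloxy)silane
Conditions: imidazole, CH2Cl2, 0 °C → rt
Reagents that add atoms: TBDPSCl, CC(C)(C)[Si](Cl)(c1ccccc1)c1ccccc1
Why: O-silylation (substitution at silicon) of the primary alcohol; TBDPS is chosen because it outlasts the selective TBS cleavage of step 9.

Step 2
Reactants: 3 tert-butyl(diphenyl)(prop-2-yn-1-yloxy)silane; 4 ethyl chloroformate
Product: 6 ethyl 4-[(tert-butyldiphenylsilyl)oxy]but-2-ynoate, via lithium acetylide 5 (not isolated)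
Conditions: n-BuLi, THF, −78 °C; then ClCO2Et, −78 → 0 °C
Reagents that add atoms: ethyl chloroformate, CCOC(=O)Cl
Why: Deprotonation of the terminal alkyne and C-acylation of the acetylide by the chloroformate (addition–elimination) gives the ynoate acceptor.

Step 3
Reactants: 6 ethyl 4-[(tert-butyldiphenylsilyl)oxy]but-2-ynoate; 7 but-3-en-1-ylmagnesium bromide
Product: 9 ethyl (2Z)-3-{[(tert-butyldiphenylsilyl)oxy]methyl}hepta-2,6-dienoate, via alkenylcopper adduct 8 (not isolated)
Conditions: 7 (2.1 equiv), CuI (1.05 equiv), THF, −40 °C; then 6, −78 °C; sat. aq NH4Cl at −78 °C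
Reagents that add atoms: but-3-en-1-ylmagnesium bromide, C=CCC[Mg]Br
Why: Stereospecific syn-carbocupration (conjugate addition) of the cuprate to the ynoate, then cold protonation with retention, puts the ester cis to CH2OTBDPS, which is the ring-trans C4=C5 geometry of the target.

Step 4
Reactants: 9 ethyl (2Z)-3-{[(tert-butyldiphenylsilyl)oxy]methyl}hepta-2,6-dienoate
Product: 10 (2Z)-3-{[(tert-butyldiphenylsilyl)oxy]methyl}hepta-2,6-dien-1-ol
Conditions: i-Bu2AlH (2.2 equiv), CH2Cl2, −78 °C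
Reagents that add atoms: none
Why: Hydride 1,2-reduction of the enoate stops at the allylic alcohol and touches neither the silyl ether nor the olefin geometry.

Step 5
Reactants: 10 (2Z)-3-{[(tert-butyldiphenylsilyl)oxy]methyl}hepta-2,6-dien-1-ol
Product: 11 (2Z)-3-{[(tert-butyldiphenylsilyl)oxy]methyl}hepta-2,6-dienal
Conditions: MnO2 (excess), CH2Cl2, rt
Reagents that add atoms: none
Why: Chemoselective allylic oxidation under neutral heterogeneous conditions gives the enal without Z/E isomerisation.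

Step 6
Reactants: 11 (2Z)-3-{[(tert-butyldiphenylsilyl)oxy]methyl}hepta-2,6-dienal; 12 tert-butyl(dimethyl)(prop-2-yn-1-yloxy)silane
Product: 14 (4R,5Z)-1-[(tert-butyldimethylsilyl)oxy]-6-{[(tert-butyldiphenylsilyl)oxy]methyl}deca-5,9-dien-2-yn-4-ol, via alkynyl(methyl)zinc 13 (not isolated)
Conditions: 12 (3 equiv), Me2Zn (3 equiv), (S,S)-ProPhenol (10 mol %), Ph3P=O (20 mol %), toluene, 0 → 4 °C
Reagents that add atoms: tert-butyl(dimethyl)(prop-2-yn-1-yloxy)silane, C#CCO[Si](C)(C)C(C)(C)C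
Why: Catalytic asymmetric alkynylation (Trost ProPhenol dinuclear zinc catalysis) delivers the alkynylzinc to one enal face and sets C6 as R, the first stereocentre; the ligand enantiomer is assigned by analogy with the published ProPhenol alkynylation sense, so the configuration is confirmed by Mosher ester analysis and the antipodal ligand is used if needed.

Step 7
Reactants: 14 (4R,5Z)-1-[(tert-butyldimethylsilyl)oxy]-6-{[(tert-butyldiphenylsilyl)oxy]methyl}deca-5,9-dien-2-yn-4-ol; 15 iodine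
Product: 17 (2Z,4R,5Z)-1-[(tert-butyldimethylsilyl)oxy]-6-{[(tert-butyldiphenylsilyl)oxy]methyl}-2-iododeca-2,5,9-trien-4-ol, via cyclic vinylalanate 16 (not isolated)
Conditions: NaAlH2(OCH2CH2OMe)2 (Red-Al), THF, 0 °C; then I2, THF, −78 °C
Reagents that add atoms: iodine, II
Why: Alkoxide-directed trans-hydroalumination of the propargylic alcohol places aluminium on the distal alkyne carbon (C11), and iodinolysis with retention gives the Z-vinyl iodide with iodine cis to the carbinol carbon.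

Step 8
Reactants: 17 (2Z,4R,5Z)-1-[(tert-butyldimethylsilyl)oxy]-6-{[(tert-butyldiphenylsilyl)oxy]methyl}-2-iododeca-2,5,9-trien-4-ol; 18 carbon monoxide
Product: 19 (5R)-3-{[(tert-butyldimethylsilyl)oxy]methyl}-5-[(1Z)-2-{[(tert-butyldiphenylsilyl)oxy]methyl}hexa-1,5-dien-1-yl]furan-2(5H)-one
Conditions: Pd(PPh3)2Cl2 (5 mol %), CO (1 atm), i-Pr2NEt, THF, rt
Reagents that add atoms: carbon monoxide, [C-]#[O+]
Why: Carbonylative lactonisation (Stille-type cyclocarbonylation): zerovalent palladium formed in situ inserts into the C–I bond, CO insertion gives an acylpalladium, and the cis-disposed C6 hydroxyl captures it to close the butenolide without touching C6.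

Step 9
Reactants: 19 (5R)-3-{[(tert-butyldimethylsilyl)oxy]methyl}-5-[(1Z)-2-{[(tert-butyldiphenylsilyl)oxy]methyl}hexa-1,5-dien-1-yl]furan-2(5H)-one
Product: 20 (5R)-5-[(1Z)-2-{[(tert-butyldiphenylsilyl)oxy]methyl}hexa-1,5-dien-1-yl]-3-(hydroxymethyl)furan-2(5H)-one
Conditions: PPTS (0.2 equiv), MeOH, rt
Reagents that add atoms: none
Why: Acid-catalysed methanolysis (selective desilylation) removes the primary TBS ether far faster than the TBDPS ether.

Step 10
Reactants: 20 (5R)-5-[(1Z)-2-{[(tert-butyldiphenylsilyl)oxy]methyl}hexa-1,5-dien-1-yl]-3-(hydroxymethyl)furan-2(5H)-one; 21 tetrabromomethane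
Product: 22 (5R)-3-(bromomethyl)-5-[(1Z)-2-{[(tert-butyldiphenylsilyl)oxy]methyl}hexa-1,5-dien-1-yl]furan-2(5H)-one
Conditions: CBr4, PPh3, CH2Cl2, 0 °C
Reagents that add atoms: tetrabromomethane, BrC(Br)(Br)Br
Why: Appel bromination converts the primary allylic alcohol into the bromide by SN2 displacement of the alkoxyphosphonium under neutral conditions that spare the base-sensitive butenolide.

Step 11
Reactants: 23 3-methylbut-3-en-1-ol
Product: 24 3-methylbut-3-enal
Conditions: Dess–Martin periodinane, CH2Cl2, 0 °C → rt; filtered and used at once as a solution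
Reagents that add atoms: none
Why: Dess–Martin oxidation under non-aqueous, near-neutral conditions gives the β,γ-unsaturated aldehyde before it can isomerise to the conjugated enal.

Step 12
Reactants: 22 (5R)-3-(bromomethyl)-5-[(1Z)-2-{[(tert-butyldiphenylsilyl)oxy]methyl}hexa-1,5-dien-1-yl]furan-2(5H)-one; 24 3-methylbut-3-enal
Product: 26 (4R,5R)-5-[(1Z)-2-{[(tert-butyldiphenylsilyl)oxy]methyl}hexa-1,5-dien-1-yl]-4-[(1S)-1-hydroxy-3-methylbut-3-en-1-yl]-3-methylideneoxolan-2-one, via allylzinc bromide 25 (not isolated)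
Conditions: Zn dust, 24 (3 equiv), THF/sat. aq NH4Cl, 0 °C → rt
Reagents that add atoms: 3-methylbut-3-enal, CC(=C)CC=O
Why: Zinc Barbier allylation (SE2′ through a Zimmerman–Traxler chair): attack through C7 anti to the C6 side chain gives the 6,7-trans lactone with the olefin moved to the exocyclic position, and the ring-fixed E allyl geometry with an equatorial aldehyde substituent gives the 7,8-anti (8S) carbinol.

Step 13
Reactants: 26 (4R,5R)-5-[(1Z)-2-{[(tert-butyldiphenylsilyl)oxy]methyl}hexa-1,5-dien-1-yl]-4-[(1S)-1-hydroxy-3-methylbut-3-en-1-yl]-3-methylideneoxolan-2-one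
Product: 27 (3aR,4S,6Z,10Z,11aR)-10-{[(tert-butyldiphenylsilyl)oxy]methyl}-4-hydroxy-6-methyl-3-methylidene-3a,4,5,8,9,11a-hexahydrocyclodeca[b]furan-2(3H)-one
Conditions: second-generation Grubbs catalyst RuCl2(=CHPh)(H2IMes)(PCy3) (15 mol % in portions), toluene, 1 mM, 80 °C
Reagents that add atoms: none
Why: Ring-closing metathesis: the ruthenium carbene formed at the C1 vinyl closes onto the 1,1-disubstituted olefin, and the strained ten-membered ring, pre-organised by the trans lactone and the C4=C5 unit, is expected to form with the ring-cis (Z) trisubstituted olefin (checked by NOE) while high dilution suppresses dimerisation.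

Step 14
Reactants: 28 methyl 2-(hydroxymethyl)prop-2-enoate
Product: 29 methyl (2R)-3-hydroxy-2-methylpropanoate
Conditions: ene-reductase (flavin-dependent Old Yellow Enzyme class), NADP+ (cat.), i-PrOH, alcohol dehydrogenase (cofactor recycling), K2HPO4/KH2PO4 buffer pH 7.0, 30 °C
Reagents that add atoms: none
Why: Biocatalytic asymmetric C=C reduction: the reduced flavin of the ene-reductase delivers hydride to the β-carbon and an active-site tyrosine protonates the α-carbon from the opposite face, giving the R ester in high ee.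

Step 15
Reactants: 29 methyl (2R)-3-hydroxy-2-methylpropanoate; 30 tert-butyl(chloro)dimethylsilane (TBSCl)
Product: 31 methyl (2R)-3-[(tert-butyldimethylsilyl)oxy]-2-methylpropanoate
Conditions: imidazole, DMF, rt
Reagents that add atoms: TBSCl, CC(C)(C)[Si](C)(C)Cl
Why: O-silylation of the primary alcohol blocks it against self-acylation in the later esterification.

Step 16
Reactants: 31 methyl (2R)-3-[(tert-butyldimethylsilyl)oxy]-2-methylpropanoate; 32 lithium hydroxide
Product: 34 (2R)-3-[(tert-butyldimethylsilyl)oxy]-2-methylpropanoic acid, via lithium carboxylate 33 (not isolated)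
Conditions: LiOH, THF/MeOH/H2O, 0 °C → rt; then 1 M HCl to pH 4, 0 °C
Reagents that add atoms: lithium hydroxide, [Li+].[OH-]
Why: Saponification (BAc2 ester hydrolysis) at low temperature followed by mild acidification gives the acid without epimerising the α-centre or cleaving the TBS ether.

Step 17
Reactants: 27 (3aR,4S,6Z,10Z,11aR)-10-{[(tert-butyldiphenylsilyl)oxy]methyl}-4-hydroxy-6-methyl-3-methylidene-3a,4,5,8,9,11a-hexahydrocyclodeca[b]furan-2(3H)-one; 34 (2R)-3-[(tert-butyldimethylsilyl)oxy]-2-methylpropanoic acid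
Product: 35 (3aR,4S,6Z,10Z,11aR)-10-{[(tert-butyldiphenylsilyl)oxy]methyl}-6-methyl-3-methylidene-2-oxo-2,3,3a,4,5,8,9,11a-octahydrocyclodeca[b]furan-4-yl (2R)-3-[(tert-butyldimethylsilyl)oxy]-2-methylpropanoate
Conditions: EDC·HCl, DMAP, CH2Cl2, 0 °C → rt
Reagents that add atoms: (2R)-3-[(tert-butyldimethylsilyl)oxy]-2-methylpropanoic acid, C[C@H](CO[Si](C)(C)C(C)(C)C)C(=O)O
Why: Steglich esterification (carbodiimide activation with DMAP acyl transfer) acylates the secondary C8 hydroxyl with retention at C8 and at the acid α-centre.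

Step 18
Reactants: 35 (3aR,4S,6Z,10Z,11aR)-10-{[(tert-butyldiphenylsilyl)oxy]methyl}-6-methyl-3-methylidene-2-oxo-2,3,3a,4,5,8,9,11a-octahydrocyclodeca[b]furan-4-yl (2R)-3-[(tert-butyldimethylsilyl)oxy]-2-methylpropanoate
Product: 36 (3aR,4S,6Z,10Z,11aR)-10-(hydroxymethyl)-6-methyl-3-methylidene-2-oxo-2,3,3a,4,5,8,9,11a-octahydrocyclodeca[b]furan-4-yl (2R)-3-hydroxy-2-methylpropanoate
Conditions: HF·pyridine, pyridine, THF, 0 °C → rt
Reagents that add atoms: none
Why: Fluoride-mediated desilylation under buffered acidic conditions cleaves both primary silyl ethers and leaves the α-methylene lactone, the ester and all stereocentres untouched.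

## Compound list

1 | prop-2-yn-1-ol | C#CCO | starting material
2 | tert-butyl(chloro)diphenylsilane | CC(C)(C)[Si](Cl)(c1ccccc1)c1ccccc1 | starting material
3 | tert-butyl(diphenyl)(prop-2-yn-1-yloxy)silane | C#CCO[Si](c1ccccc1)(c1ccccc1)C(C)(C)C | intermediate
4 | ethyl chloroformate | CCOC(=O)Cl | starting material
5 | lithium acetylide of 3 (not isolated) | [Li]C#CCO[Si](c1ccccc1)(c1ccccc1)C(C)(C)C | intermediate
6 | ethyl 4-[(tert-butyldiphenylsilyl)oxy]but-2-ynoate | CCOC(=O)C#CCO[Si](c1ccccc1)(c1ccccc1)C(C)(C)C | intermediate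
7 | but-3-en-1-ylmagnesium bromide | C=CCC[Mg]Br | starting material
8 | alkenylcopper adduct of 6 (copper on C2, cis to the butenyl group; drawn without its magnesium counter-ion; not isolated) | CCOC(=O)/C([Cu])=C(\CO[Si](c1ccccc1)(c1ccccc1)C(C)(C)C)CCC=C | intermediate
9 | ethyl (2Z)-3-{[(tert-butyldiphenylsilyl)oxy]methyl}hepta-2,6-dienoate | CCOC(=O)/C=C(\CO[Si](c1ccccc1)(c1ccccc1)C(C)(C)C)CCC=C | intermediate
10 | (2Z)-3-{[(tert-butyldiphenylsilyl)oxy]methyl}hepta-2,6-dien-1-ol | OC/C=C(\CO[Si](c1ccccc1)(c1ccccc1)C(C)(C)C)CCC=C | intermediate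
11 | (2Z)-3-{[(tert-butyldiphenylsilyl)oxy]methyl}hepta-2,6-dienal | O=C/C=C(\CO[Si](c1ccccc1)(c1ccccc1)C(C)(C)C)CCC=C | intermediate
12 | tert-butyl(dimethyl)(prop-2-yn-1-yloxy)silane | C#CCO[Si](C)(C)C(C)(C)C | starting material
13 | {3-[(tert-butyldimethylsilyl)oxy]prop-1-yn-1-yl}(methyl)zinc (not isolated) | C[Zn]C#CCO[Si](C)(C)C(C)(C)C | intermediate
14 | (4R,5Z)-1-[(tert-butyldimethylsilyl)oxy]-6-{[(tert-butyldiphenylsilyl)oxy]methyl}deca-5,9-dien-2-yn-4-ol | O[C@@H](C#CCO[Si](C)(C)C(C)(C)C)/C=C(\CO[Si](c1ccccc1)(c1ccccc1)C(C)(C)C)CCC=C | intermediate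
15 | iodine | II | starting material
16 | sodium salt of the five-membered oxa-alanate ring (O–C6–C7=C11–Al, two 2-methoxyethoxy groups on Al; not isolated) | COCCO[Al-]1(OCCOC)O[C@H](/C=C(\CO[Si](c2ccccc2)(c2ccccc2)C(C)(C)C)CCC=C)C=C1CO[Si](C)(C)C(C)(C)C.[Na+] | intermediate
17 | (2Z,4R,5Z)-1-[(tert-butyldimethylsilyl)oxy]-6-{[(tert-butyldiphenylsilyl)oxy]methyl}-2-iododeca-2,5,9-trien-4-ol | O[C@@H](/C=C(\I)CO[Si](C)(C)C(C)(C)C)/C=C(\CO[Si](c1ccccc1)(c1ccccc1)C(C)(C)C)CCC=C | intermediate
18 | carbon monoxide | [C-]#[O+] | starting material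
19 | (5R)-3-{[(tert-butyldimethylsilyl)oxy]methyl}-5-[(1Z)-2-{[(tert-butyldiphenylsilyl)oxy]methyl}hexa-1,5-dien-1-yl]furan-2(5H)-one | O=C1O[C@H](/C=C(\CO[Si](c2ccccc2)(c2ccccc2)C(C)(C)C)CCC=C)C=C1CO[Si](C)(C)C(C)(C)C | intermediate
20 | (5R)-5-[(1Z)-2-{[(tert-butyldiphenylsilyl)oxy]methyl}hexa-1,5-dien-1-yl]-3-(hydroxymethyl)furan-2(5H)-one | O=C1O[C@H](/C=C(\CO[Si](c2ccccc2)(c2ccccc2)C(C)(C)C)CCC=C)C=C1CO | intermediate
21 | tetrabromomethane | BrC(Br)(Br)Br | starting material
22 | (5R)-3-(bromomethyl)-5-[(1Z)-2-{[(tert-butyldiphenylsilyl)oxy]methyl}hexa-1,5-dien-1-yl]furan-2(5H)-one | O=C1O[C@H](/C=C(\CO[Si](c2ccccc2)(c2ccccc2)C(C)(C)C)CCC=C)C=C1CBr | intermediate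
23 | 3-methylbut-3-en-1-ol | CC(=C)CCO | starting material
24 | 3-methylbut-3-enal | CC(=C)CC=O | intermediate
25 | allylzinc bromide from 22 (zinc on the former CH2Br carbon; not isolated) | O=C1O[C@H](/C=C(\CO[Si](c2ccccc2)(c2ccccc2)C(C)(C)C)CCC=C)C=C1C[Zn]Br | intermediate
26 | (4R,5R)-5-[(1Z)-2-{[(tert-butyldiphenylsilyl)oxy]methyl}hexa-1,5-dien-1-yl]-4-[(1S)-1-hydroxy-3-methylbut-3-en-1-yl]-3-methylideneoxolan-2-one | C=C1C(=O)O[C@H](/C=C(\CO[Si](c2ccccc2)(c2ccccc2)C(C)(C)C)CCC=C)[C@H]1[C@@H](O)CC(C)=C | intermediate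
27 | (3aR,4S,6Z,10Z,11aR)-10-{[(tert-butyldiphenylsilyl)oxy]methyl}-4-hydroxy-6-methyl-3-methylidene-3a,4,5,8,9,11a-hexahydrocyclodeca[b]furan-2(3H)-one | C=C1C(=O)O[C@@H]2/C=C(\CO[Si](c3ccccc3)(c3ccccc3)C(C)(C)C)CC/C=C(/C)C[C@H](O)[C@@H]12 | intermediate
28 | methyl 2-(hydroxymethyl)prop-2-enoate | C=C(CO)C(=O)OC | starting material
29 | methyl (2R)-3-hydroxy-2-methylpropanoate | C[C@H](CO)C(=O)OC | intermediate
30 | tert-butyl(chloro)dimethylsilane | CC(C)(C)[Si](C)(C)Cl | starting material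
31 | methyl (2R)-3-[(tert-butyldimethylsilyl)oxy]-2-methylpropanoate | C[C@H](CO[Si](C)(C)C(C)(C)C)C(=O)OC | intermediate
32 | lithium hydroxide | [Li+].[OH-] | starting material
33 | lithium (2R)-3-[(tert-butyldimethylsilyl)oxy]-2-methylpropanoate (not isolated) | C[C@H](CO[Si](C)(C)C(C)(C)C)C(=O)[O-].[Li+] | intermediate
34 | (2R)-3-[(tert-butyldimethylsilyl)oxy]-2-methylpropanoic acid | C[C@H](CO[Si](C)(C)C(C)(C)C)C(=O)O | intermediate
35 | (3aR,4S,6Z,10Z,11aR)-10-{[(tert-butyldiphenylsilyl)oxy]methyl}-6-methyl-3-methylidene-2-oxo-2,3,3a,4,5,8,9,11a-octahydrocyclodeca[b]furan-4-yl (2R)-3-[(tert-butyldimethylsilyl)oxy]-2-methylpropanoate | C=C1C(=O)O[C@@H]2/C=C(\CO[Si](c3ccccc3)(c3ccccc3)C(C)(C)C)CC/C=C(/C)C[C@H](OC(=O)[C@H](C)CO[Si](C)(C)C(C)(C)C)[C@@H]12 | intermediate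
36 | (3aR,4S,6Z,10Z,11aR)-10-(hydroxymethyl)-6-methyl-3-methylidene-2-oxo-2,3,3a,4,5,8,9,11a-octahydrocyclodeca[b]furan-4-yl (2R)-3-hydroxy-2-methylpropanoate | C=C1C(=O)O[C@@H]2/C=C(\CO)CC/C=C(/C)C[C@H](OC(=O)[C@H](C)CO)[C@@H]12 | target

## Step count and risk

Total step count: 18. Longest linear sequence: 14 steps (steps 1–10, 12, 13, 17, 18); steps 11 and 14–16 are side branches.

The three steps most likely to fail:

Step 13 (macrocyclic ring-closing metathesis; the risks are dimerisation, catalyst capture by the free carbinol or the acrylate-type olefin, or the wrong olefin geometry). The fallback sets out from 26 and comes back at 35. Compound 26 is esterified first with 34 (EDC·HCl, DMAP, CH2Cl2) to give the C8 ester of the seco-diene F4. Me2NH (THF, 0 °C) then adds in Michael fashion to the exocyclic methylene to give the 13-(dimethylamino) adduct F5, whose new C11 centre is of no consequence. As its p-toluenesulfonate salt, this adduct is cyclised with the second-generation Hoveyda–Grubbs catalyst RuCl2(=CH-2-(i-PrO)C6H4)(H2IMes) (toluene, 1 mM, 80 °C) to the macrocyclic amine F6. MeI gives the quaternary ammonium iodide F7, and aqueous NaHCO3 eliminates trimethylamine to restore the methylene and deliver 35, which continues with step 18.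

Step 12 (Barbier allylation; the risks are isomerisation of aldehyde 24 in the aqueous medium, 1,4-elimination of the allylzinc with opening of the lactone, or low selectivity at C8). The fallback sets out from 22 and comes back at 26. The bromide is converted with bis(pinacolato)diboron and Pd2(dba)3 (cat.) in THF into the allylboronate (5R)-5-[(1Z)-2-{[(tert-butyldiphenylsilyl)oxy]methyl}hexa-1,5-dien-1-yl]-3-[(4,4,5,5-tetramethyl-1,3,2-dioxaborolan-2-yl)methyl]furan-2(5H)-one F3. This is combined with 24 and Sc(OTf)3 (10 mol %) in toluene at −78 °C. The anhydrous, Lewis-acid-catalysed allylboration runs through a closed six-membered chair and gives the same anti, trans product 26 after aqueous work-up.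

Step 6 (asymmetric alkynylation; the risks are low rate or low ee on the hindered Z-enal, or Z/E drift of 11). The fallback sets out from 9 and comes back at 14. Ester 9 is converted with MeNHOMe·HCl and i-PrMgCl (THF, −20 °C) into the Weinreb amide (2Z)-3-{[(tert-butyldiphenylsilyl)oxy]methyl}-N-methoxy-N-methylhepta-2,6-dienamide F1. The lithium acetylide of 12 (n-BuLi, THF, −78 °C) turns it into the ynone (5Z)-1-[(tert-butyldimethylsilyl)oxy]-6-{[(tert-butyldiphenylsilyl)oxy]methyl}deca-5,9-dien-2-yn-4-one F2. Corey–Bakshi–Shibata reduction with (R)-2-methyl-CBS-oxazaborolidine (20 mol %) and catecholborane (toluene, −78 °C), in which the slim alkynyl group acts as the small substituent and the branched alkenyl group as the large one, gives the (4R)-alcohol 14.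

## Further compounds

F1 | step 6 | (2Z)-3-{[(tert-butyldiphenylsilyl)oxy]methyl}-N-methoxy-N-methylhepta-2,6-dienamide | CON(C)C(=O)/C=C(\CO[Si](c1ccccc1)(c1ccccc1)C(C)(C)C)CCC=C
F2 | step 6 | (5Z)-1-[(tert-butyldimethylsilyl)oxy]-6-{[(tert-butyldiphenylsilyl)oxy]methyl}deca-5,9-dien-2-yn-4-one | O=C(C#CCO[Si](C)(C)C(C)(C)C)/C=C(\CO[Si](c1ccccc1)(c1ccccc1)C(C)(C)C)CCC=C
F3 | step 12 | (5R)-5-[(1Z)-2-{[(tert-butyldiphenylsilyl)oxy]methyl}hexa-1,5-dien-1-yl]-3-[(4,4,5,5-tetramethyl-1,3,2-dioxaborolan-2-yl)methyl]furan-2(5H)-one | O=C1O[C@H](/C=C(\CO[Si](c2ccccc2)(c2ccccc2)C(C)(C)C)CCC=C)C=C1CB3OC(C)(C)C(C)(C)O3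
F4 | step 13 | (1S)-1-[(2R,3R)-2-[(1Z)-2-{[(tert-butyldiphenylsilyl)oxy]methyl}hexa-1,5-dien-1-yl]-4-methylidene-5-oxooxolan-3-yl]-3-methylbut-3-en-1-yl (2R)-3-[(tert-butyldimethylsilyl)oxy]-2-methylpropanoate (C8 ester of 26) | C=C1C(=O)O[C@H](/C=C(\CO[Si](c2ccccc2)(c2ccccc2)C(C)(C)C)CCC=C)[C@H]1[C@@H](OC(=O)[C@H](C)CO[Si](C)(C)C(C)(C)C)CC(C)=C
F5 | step 13 | dimethylamine Michael adduct of F4 (CH2NMe2 on C11 in place of the exocyclic methylene, C11 configuration not defined) | CN(C)CC1C(=O)O[C@H](/C=C(\CO[Si](c2ccccc2)(c2ccccc2)C(C)(C)C)CCC=C)[C@H]1[C@@H](OC(=O)[C@H](C)CO[Si](C)(C)C(C)(C)C)CC(C)=C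
F6 | step 13 | macrocyclic amine: 35 carrying CH2NMe2 on C11 in place of the exocyclic methylene (C11 configuration not defined) | CN(C)CC1C(=O)O[C@@H]2/C=C(\CO[Si](c3ccccc3)(c3ccccc3)C(C)(C)C)CC/C=C(/C)C[C@H](OC(=O)[C@H](C)CO[Si](C)(C)C(C)(C)C)[C@@H]12
F7 | step 13 | trimethylammonium iodide obtained from F6 and MeI | C[N+](C)(C)CC1C(=O)O[C@@H]2/C=C(\CO[Si](c3ccccc3)(c3ccccc3)C(C)(C)C)CC/C=C(/C)C[C@H](OC(=O)[C@H](C)CO[Si](C)(C)C(C)(C)C)[C@@H]12.[I-]
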